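All runs are simulated from invented constants; the scatter is artificial.

Late in the north run starting material reads 0% at 12.0 min and target is sinking, so that run's peak lies earlier, and we ask how long the supply of starting material lasts.

- north: starting material 0.50 M; partner 0.83 M; run made earlier
- flask: starting material 0.50 M; partner 0.550 M; time 50 min

- north (time / min: target / %, starting material / %): 3.00: 32.9, 16.5; 6.00: 38.7, 2.8; 10.0: 32.9, 0.2; 12.0: 32.6, 0; 15.0: 30.3, 0

(standard deviation of a reading: 0.5 percentage points)

- the moment within 50 min at which there is most target
- the amount of target, in percent of the starting material charged, at that time
- earliest time at which at least nineteen twentieths of that best amount are there, in min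
- latest time at which they still are, in min



How fast does starting material go? Between the readings at 3.00 min and 6.00 min its share falls by half every 1.17 min; we carry this halving time forward.

Does it hold while target forms? From the charge to the first reading the same reckoning gives 1.15 min, so in the north run the loss reads as one steady rate, and we expect the same halving time in the flask with less partner.

How many halvings stand at the highest north reading of target? There are 5.13 at 6.00 min, with 2.8% left, so we put the flask's peak at 5 halvings, 5.85 min.

The forecast, which calls the loss “mostly first-order, with little dependence on partner”, puts the peak later than we do, at 6.5 min, with 29% and a window from 3.9 min to 10 min.

The flask gives its peak at 5.88 min, with 29.7%, and a narrower window, from 4.51 min to 7.74 min.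

    starting material → open intermediate (k = 0.0100 /s)
    partner → second intermediate (k = 0.00190 /s)
    open intermediate + second intermediate → target (k = 0.750 /M/s)
    2 open intermediate → homo product (k = 0.0720 /M/s)
    target ⇌ isomer of the product (K = 1.10, k = 0.00300 /s)
    open intermediate → decomposed reagent (k = 0.00280 /s)

At that peak the flask has passed 5.03 halvings of starting material, but partner, with a half-life of 6.1 min by its loss to second intermediate alone, is slower and has passed 0.964. Partner still stands at 51.1% of its charge, while homo product holds more of the starting material than target does, 40.3% against 29.7%. Take the neighbour flask with 2.0 M of starting material, where partner stands at 0.275 equiv. If the halving time holds there, starting material falls under a fiftieth in 6.60 min, close to the 6.1 min that partner takes to fall by half, so we expect starting material to run out first. The computed neighbour flask has starting material running out first, and its best is 9.36%.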